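**Retrosynthetic overview**
1. Target 12 ⇐ acid 11: the cyclohexanone ring is closed last by intramolecular Friedel–Crafts acylation of the hydroquinone ring; the naphthalene and benzene rings are bought intact.
2. 11 ⇐ enoate 10 ⇐ aryl allyl ether 8: the diaryl-methine C–C bond comes from an aromatic Claisen shift that carries the configuration from an O-bearing carbon to C4.
3. 8 ⇐ diazo ester 6 + phenol 7: the stereo-defining bond is the ether C–O bond, made by enantioselective O–H insertion.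
4. 6 ⇐ 5 ⇐ 4 ⇐ bromide 2 + acid 3 ⇐ naphthol 1: diazo transfer, benzylation, Heck coupling, para-bromination.

Assumption: 5-methoxynaphthalen-1-ol (1) is taken as a low-cost catalogue chemical.

**Step 1**
Reactants: 1 5-methoxynaphthalen-1-ol
Product: 2 4-bromo-5-methoxynaphthalen-1-ol
Conditions: NBS (1.0 equiv), MeCN, −30 °C to 0 °C, dark
Reagents that add atoms: N-bromosuccinimide, O=C1CCC(=O)N1Br
Why: Electrophilic aromatic bromination, in which the free OH is the strongest donor and directs to its para position (C4), so bromine enters peri to the methoxy group.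

**Step 2**
Reactants: 2 4-bromo-5-methoxynaphthalen-1-ol, 3 but-3-enoic acid
Product: 4 (3E)-4-(4-hydroxy-8-methoxynaphthalen-1-yl)but-3-enoic acid
Conditions: Pd(OAc)2 (5 mol%), P(o-tol)3 (12 mol%), Et3N (4 equiv), MeCN, 85 °C, argon; HCl work-up
Reagents that add atoms: none
Why: Mizoroki–Heck reaction, in which the aryl group adds to the terminal alkene carbon and β-hydride elimination toward the benzylic hydrogen gives the aryl-conjugated E-alkene.

**Step 3**
Reactants: 4 (3E)-4-(4-hydroxy-8-methoxynaphthalen-1-yl)but-3-enoic acid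
Product: 5 benzyl (3E)-4-[4-(benzyloxy)-8-methoxynaphthalen-1-yl]but-3-enoate
Conditions: BnBr (2.3 equiv), K2CO3 (2.5 equiv), DMF, 23 °C
Reagents that add atoms: benzyl bromide, BrCc1ccccc1
Why: Williamson etherification of the naphthol and O-alkylation of the carboxylate in one operation, giving groups that all leave later by hydrogenolysis.

**Step 4**
Reactants: 5 benzyl (3E)-4-[4-(benzyloxy)-8-methoxynaphthalen-1-yl]but-3-enoate
Product: 6 benzyl (3E)-4-[4-(benzyloxy)-8-methoxynaphthalen-1-yl]-2-diazobut-3-enoate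
Conditions: p-ABSA (1.3 equiv), DBU (1.5 equiv), MeCN, 0 °C, 2 h; used at once
Reagents that add atoms: 4-acetamidobenzenesulfonyl azide, CC(=O)Nc1ccc(cc1)S(=O)(=O)N=[N+]=[N-]
Why: Regitz diazo transfer to the doubly activated (allylic and α to the ester) methylene, the standard entry to styryl diazoacetates.

**Step 5**
Reactants: 6 benzyl (3E)-4-[4-(benzyloxy)-8-methoxynaphthalen-1-yl]-2-diazobut-3-enoate, 7 4-(benzyloxy)phenol
Product: 8 benzyl (2S,3E)-2-[4-(benzyloxy)phenoxy]-4-[4-(benzyloxy)-8-methoxynaphthalen-1-yl]but-3-enoate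
Conditions: Rh2(O2CCPh3)4 (1 mol%), (S)-6,6'-bis(2,4,6-triisopropylphenyl)-1,1'-spirobiindane-7,7'-diyl hydrogen phosphate (2 mol%), 7 (1.5 equiv), CHCl3, 0 °C, 6 added over 2 h
Reagents that add atoms: none
Why: Proposed new method: the dirhodium carbene from 6 is attacked at the carbene carbon by the phenol oxygen (the aryl-substituted vinyl terminus is too hindered for vinylogous attack), and the metal-associated oxonium ylide is protonated at C2 inside the chiral phosphate pocket by a proton-shuttle 1,2-shift, which fixes the (2S) C–O stereocentre; the closest known chemistry is cooperative dirhodium/chiral spiro phosphoric acid O–H insertion (phenols with aryl diazoacetates, water with alkenyl diazoacetates), not yet shown for a phenol with an alkenyl diazoacetate.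

**Step 6**
Reactants: 8 benzyl (2S,3E)-2-[4-(benzyloxy)phenoxy]-4-[4-(benzyloxy)-8-methoxynaphthalen-1-yl]but-3-enoate
Product: 10 benzyl (2E,4R)-4-[5-(benzyloxy)-2-hydroxyphenyl]-4-[4-(benzyloxy)-8-methoxynaphthalen-1-yl]but-2-enoate, via ortho-dienone 9 (not isolated)
Conditions: 1,2-dichlorobenzene (degassed), BHT (5 mol%), 170 °C, 3 h, argon
Reagents that add atoms: none
Why: Aromatic Claisen rearrangement through a chair transition state with the ester pseudo-equatorial, which bonds the ring carbon ortho to oxygen to C4 on the face that carried the C–O bond, so (2S) becomes (4R) with an E-enoate, and tautomerisation of the dienone restores the phenol.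

**Step 7**
Reactants: 10 benzyl (2E,4R)-4-[5-(benzyloxy)-2-hydroxyphenyl]-4-[4-(benzyloxy)-8-methoxynaphthalen-1-yl]but-2-enoate
Product: 11 (4R)-4-(2,5-dihydroxyphenyl)-4-(4-hydroxy-8-methoxynaphthalen-1-yl)butanoic acid
Conditions: H2 (1 atm), 10% Pd/C, EtOAc–MeOH 1:1, 23 °C; filtered and concentrated under argon
Reagents that add atoms: none
Why: Catalytic hydrogenation of the enoate together with hydrogenolysis of both benzyl ethers and the benzyl ester under neutral conditions, which leaves the C4 stereocentre untouched and the methyl ether in place.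

**Step 8**
Reactants: 11 (4R)-4-(2,5-dihydroxyphenyl)-4-(4-hydroxy-8-methoxynaphthalen-1-yl)butanoic acid
Product: 12 (4R)-5,8-dihydroxy-4-(4-hydroxy-8-methoxynaphthalen-1-yl)-3,4-dihydronaphthalen-1(2H)-one
Conditions: P2O5 in MeSO3H (1:10 w/w), 23 °C, argon, 1–2 h; poured onto ice
Reagents that add atoms: none
Why: Intramolecular Friedel–Crafts acylation closing the six-membered ring at the only hydroquinone carbon next to the side chain, which is ortho to an OH and gives a hydrogen-bonded hydroxy ketone, whereas naphthalene C2 is meta to its OH and does not compete.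

**Compound list**
1 | 5-methoxynaphthalen-1-ol | COc1cccc2c(O)cccc12 | starting material
2 | 4-bromo-5-methoxynaphthalen-1-ol | COc1cccc2c(O)ccc(Br)c12 | intermediate
3 | but-3-enoic acid | C=CCC(=O)O | starting material
4 | (3E)-4-(4-hydroxy-8-methoxynaphthalen-1-yl)but-3-enoic acid | COc1cccc2c(O)ccc(/C=C/CC(=O)O)c12 | intermediate
5 | benzyl (3E)-4-[4-(benzyloxy)-8-methoxynaphthalen-1-yl]but-3-enoate | COc1cccc2c(OCc3ccccc3)ccc(/C=C/CC(=O)OCc3ccccc3)c12 | intermediate
6 | benzyl (3E)-4-[4-(benzyloxy)-8-methoxynaphthalen-1-yl]-2-diazobut-3-enoate | COc1cccc2c(OCc3ccccc3)ccc(/C=C/C(=[N+]=[N-])C(=O)OCc3ccccc3)c12 | intermediate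
7 | 4-(benzyloxy)phenol | Oc1ccc(OCc2ccccc2)cc1 | starting material
8 | benzyl (2S,3E)-2-[4-(benzyloxy)phenoxy]-4-[4-(benzyloxy)-8-methoxynaphthalen-1-yl]but-3-enoate | O=C(OCc1ccccc1)[C@@H](Oc1ccc(OCc2ccccc2)cc1)/C=C/c1ccc(OCc2ccccc2)c2cccc(OC)c12 | intermediate
9 | benzyl (2E,4S)-4-[(1S)-3-(benzyloxy)-6-oxocyclohexa-2,4-dien-1-yl]-4-[4-(benzyloxy)-8-methoxynaphthalen-1-yl]but-2-enoate (ortho-dienone) | O=C(OCc1ccccc1)/C=C/[C@@H]([C@H]1C=C(OCc2ccccc2)C=CC1=O)c1ccc(OCc2ccccc2)c2cccc(OC)c12 | intermediate (not isolated)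
10 | benzyl (2E,4R)-4-[5-(benzyloxy)-2-hydroxyphenyl]-4-[4-(benzyloxy)-8-methoxynaphthalen-1-yl]but-2-enoate | O=C(OCc1ccccc1)/C=C/[C@@H](c1cc(OCc2ccccc2)ccc1O)c1ccc(OCc2ccccc2)c2cccc(OC)c12 | intermediate
11 | (4R)-4-(2,5-dihydroxyphenyl)-4-(4-hydroxy-8-methoxynaphthalen-1-yl)butanoic acid | O=C(O)CC[C@@H](c1cc(O)ccc1O)c1ccc(O)c2cccc(OC)c12 | intermediate
12 | (4R)-5,8-dihydroxy-4-(4-hydroxy-8-methoxynaphthalen-1-yl)-3,4-dihydronaphthalen-1(2H)-one | COc1cccc2c(O)ccc([C@H]3CCC(=O)c4c(O)ccc(O)c43)c12 | target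

**Count**
Total steps: 8. Longest linear sequence: 8 (1 to 12); 3 and 7 enter as bought compounds.

**Steps most likely to fail, with fallbacks**

Step 5 (the proposed new step). The phenol may attack the vinyl terminus, protonation may occur at C4 to give the achiral enol ether, or the ee or sense of induction may be wrong; in the last case the mirror-image acid is used. The fallback is known chemistry and runs from 6 back to 8. Dirhodium/chiral spiro phosphoric acid O–H insertion of water, established for alkenyl diazoacetates (Rh2(O2CCPh3)4, the acid antipode that gives the 2R alcohol, H2O, CHCl3), gives benzyl (2R,3E)-4-[4-(benzyloxy)-8-methoxynaphthalen-1-yl]-2-hydroxybut-3-enoate F1. Mitsunobu etherification of F1 with 7 (PPh3, DIAD, toluene, 0 °C) inverts C2 and gives 8.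

Step 6. The shift needs about 170 °C. The ester may sit pseudo-axial in part, which gives the Z-enoate with the opposite C4 configuration. The new phenol can also add to the enoate (oxa-Michael), and the ether can ionise. The fallback replaces the sigmatropic shift by a palladium-catalysed allyl–aryl coupling and runs from 6 to 11.
- Water O–H insertion as above, with the other acid antipode, gives benzyl (2S,3E)-4-[4-(benzyloxy)-8-methoxynaphthalen-1-yl]-2-hydroxybut-3-enoate F2.
- Ac2O, pyridine gives benzyl (2S,3E)-2-(acetyloxy)-4-[4-(benzyloxy)-8-methoxynaphthalen-1-yl]but-3-enoate F3.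
- The aryl partner is made from bromohydroquinone: BnBr, K2CO3 gives 2-bromo-1,4-bis(benzyloxy)benzene F4, then n-BuLi, B(OiPr)3 and aqueous acid give [2,5-bis(benzyloxy)phenyl]boronic acid F5.
- γ-Selective coupling of F3 with F5 (Pd(OAc)2, 1,10-phenanthroline, AgSbF6, 1,2-dichloroethane, 60 °C) proceeds with 1,3-syn chirality transfer, the same stereochemical course as the Claisen shift, and gives benzyl (2E,4R)-4-[2,5-bis(benzyloxy)phenyl]-4-[4-(benzyloxy)-8-methoxynaphthalen-1-yl]but-2-enoate F6.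
- H2, Pd/C converts F6 into 11.

Step 8. Strong acid on a triphenolic diaryl methine may cause retro-Friedel–Crafts scrambling or racemisation, and O-acylation may compete. The fallback closes the ring with all phenols benzylated and deprotects last; it runs from 10 to 12.
- H2 (4 atm), RhCl(PPh3)3, benzene–EtOH saturates the alkene only and gives benzyl (4R)-4-[5-(benzyloxy)-2-hydroxyphenyl]-4-[4-(benzyloxy)-8-methoxynaphthalen-1-yl]butanoate F7.
- BnBr, K2CO3, DMF gives benzyl (4R)-4-[2,5-bis(benzyloxy)phenyl]-4-[4-(benzyloxy)-8-methoxynaphthalen-1-yl]butanoate F8.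
- LiOH, THF–H2O gives (4R)-4-[2,5-bis(benzyloxy)phenyl]-4-[4-(benzyloxy)-8-methoxynaphthalen-1-yl]butanoic acid F9.
- TFAA, CH2Cl2, 0 °C to 23 °C cyclises ortho to a benzyloxy group and gives (4R)-5,8-bis(benzyloxy)-4-[4-(benzyloxy)-8-methoxynaphthalen-1-yl]-3,4-dihydronaphthalen-1(2H)-one F10.
- H2, Pd/C converts F10 into 12.

**Further compounds**
F1 | step 5 | benzyl (2R,3E)-4-[4-(benzyloxy)-8-methoxynaphthalen-1-yl]-2-hydroxybut-3-enoate | O=C(OCc1ccccc1)[C@H](O)/C=C/c1ccc(OCc2ccccc2)c2cccc(OC)c12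
F2 | step 6 | benzyl (2S,3E)-4-[4-(benzyloxy)-8-methoxynaphthalen-1-yl]-2-hydroxybut-3-enoate | O=C(OCc1ccccc1)[C@@H](O)/C=C/c1ccc(OCc2ccccc2)c2cccc(OC)c12
F3 | step 6 | benzyl (2S,3E)-2-(acetyloxy)-4-[4-(benzyloxy)-8-methoxynaphthalen-1-yl]but-3-enoate | O=C(OCc1ccccc1)[C@@H](OC(C)=O)/C=C/c1ccc(OCc2ccccc2)c2cccc(OC)c12
F4 | step 6 | 2-bromo-1,4-bis(benzyloxy)benzene | Brc1cc(OCc2ccccc2)ccc1OCc1ccccc1
F5 | step 6 | [2,5-bis(benzyloxy)phenyl]boronic acid | OB(O)c1cc(OCc2ccccc2)ccc1OCc1ccccc1
F6 | step 6 | benzyl (2E,4R)-4-[2,5-bis(benzyloxy)phenyl]-4-[4-(benzyloxy)-8-methoxynaphthalen-1-yl]but-2-enoate | O=C(OCc1ccccc1)/C=C/[C@@H](c1cc(OCc2ccccc2)ccc1OCc1ccccc1)c1ccc(OCc2ccccc2)c2cccc(OC)c12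
F7 | step 8 | benzyl (4R)-4-[5-(benzyloxy)-2-hydroxyphenyl]-4-[4-(benzyloxy)-8-methoxynaphthalen-1-yl]butanoate | O=C(OCc1ccccc1)CC[C@@H](c1cc(OCc2ccccc2)ccc1O)c1ccc(OCc2ccccc2)c2cccc(OC)c12
F8 | step 8 | benzyl (4R)-4-[2,5-bis(benzyloxy)phenyl]-4-[4-(benzyloxy)-8-methoxynaphthalen-1-yl]butanoate | O=C(OCc1ccccc1)CC[C@@H](c1cc(OCc2ccccc2)ccc1OCc1ccccc1)c1ccc(OCc2ccccc2)c2cccc(OC)c12
F9 | step 8 | (4R)-4-[2,5-bis(benzyloxy)phenyl]-4-[4-(benzyloxy)-8-methoxynaphthalen-1-yl]butanoic acid | O=C(O)CC[C@@H](c1cc(OCc2ccccc2)ccc1OCc1ccccc1)c1ccc(OCc2ccccc2)c2cccc(OC)c12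
F10 | step 8 | (4R)-5,8-bis(benzyloxy)-4-[4-(benzyloxy)-8-methoxynaphthalen-1-yl]-3,4-dihydronaphthalen-1(2H)-one | COc1cccc2c(OCc3ccccc3)ccc([C@H]3CCC(=O)c4c(OCc5ccccc5)ccc(OCc5ccccc5)c43)c12
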